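**Retrosynthetic overview**
1. Target 21 ⇐ trans-diaxial bromohydrin 19 (OH → Cl with retention through bromine participation) ⇐ epoxide 18 (HBr, trans-diaxial opening).
2. Oxane ring ⇐ 6-endo bromoetherification of tertiary alcohol 17; this is the only ring that is built, and it is closed after the carbon skeleton is complete.
3. 17 ⇐ allyl carbinol 10 (allyl → homoprenyl by hydroboration, oxidation, Wittig).
4. Key C–C bond (C5–C6 of the oxane) ⇐ catalytic asymmetric allylboration of methyl ketone 4 with allylboronate 8.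
5. 4 ⇐ cis-(+)-limonene oxide 2; the cyclohexane ring, its C1' stereocentre and the epoxide face come from the chiral pool.

Assumption: (R)-3,3'-Br2-BINOL is taken to deliver allyl to the Re face of a methyl ketone RL–CO–CH3 (acetophenone → (R)-carbinol); this sense is recalled, not verified, so a calibration run on acetophenone fixes the choice and the equally available (S)-catalyst is used if the sense is opposite.

**Route**

Step 1
Reactants: 1 (+)-limonene oxide (commercial, about 1:1 cis/trans, 4R)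
Product: 2 cis-(+)-limonene oxide [(1R,4R,6S)-1-methyl-4-(prop-1-en-2-yl)-7-oxabicyclo[4.1.0]heptane; epoxide oxygen anti to the isopropenyl group]
Conditions: pyrrolidine (0.6 equiv), H2O, reflux, 24 h; dilute HCl wash; distillation
Reagents that add atoms: none
Why: Kinetic separation by aminolysis (SN2 epoxide opening): only the trans isomer can be opened trans-diaxially at its secondary carbon (Fürst–Plattner), whereas the cis isomer would need attack at the tertiary carbon and is recovered with its three stereocentres intact.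

Step 2
Reactants: 2 cis-(+)-limonene oxide
Product: 4 1-[(1S,3R,6R)-6-methyl-7-oxabicyclo[4.1.0]heptan-3-yl]ethan-1-one, via secondary ozonide 3 (not isolated)
Conditions: O3, CH2Cl2, −78 °C; then Me2S, −78 °C → rt
Reagents that add atoms: ozone, [O-][O+]=O
Why: Ozonolysis with reductive work-up cleaves the only C=C bond (isopropenyl) to the methyl ketone, leaving the epoxide and all stereocentres untouched.

Step 3
Reactants: 5 allylmagnesium bromide (CH2=CHCH2MgBr); 6 triisopropyl borate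
Product: 8 allyldiisopropoxyborane (diisopropyl allylboronate), via bromomagnesium allyltriisopropoxyborate 7 (not isolated)
Conditions: Et2O, −78 °C → rt; then HCl (1 M in Et2O, 1.0 equiv), 0 °C; filter; distil
Reagents that add atoms: none
Why: Transmetalation of the Grignard reagent to boron gives the ate complex, and protonolysis of one isopropoxide releases the distillable allylboronate; no stereocentre is involved.

Step 4 (key step)
Reactants: 4 1-[(1S,3R,6R)-6-methyl-7-oxabicyclo[4.1.0]heptan-3-yl]ethan-1-one; 8 allyldiisopropoxyborane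
Product: 10 (2R)-2-[(1S,3R,6R)-6-methyl-7-oxabicyclo[4.1.0]heptan-3-yl]pent-4-en-2-ol, via diisopropyl borate ester 9 (not isolated)
Conditions: 8 (1.5 equiv), (R)-3,3'-Br2-BINOL (15 mol %), PhCF3/PhMe 3:1, −35 °C, 48 h; aq. NaHCO3
Reagents that add atoms: none
Why: Chiral-diol-catalysed asymmetric allylboration of a ketone (carbonyl allylation) runs through a closed chair-like six-membered transition state with the cyclohexyl group equatorial, and the catalyst-bound boronate adds to the Re face to set the (R) tertiary carbinol under catalyst control, because the neighbouring ring CH has two nearly identical CH2 arms and exerts no bias.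

Step 5
Reactants: 10 (2R)-2-[(1S,3R,6R)-6-methyl-7-oxabicyclo[4.1.0]heptan-3-yl]pent-4-en-2-ol
Product: 11 triethyl{[(2R)-2-[(1S,3R,6R)-6-methyl-7-oxabicyclo[4.1.0]heptan-3-yl]pent-4-en-2-yl]oxy}silane
Conditions: TESOTf (1.3 equiv), 2,6-lutidine (2.5 equiv), CH2Cl2, −78 °C
Reagents that add atoms: triethylsilyl trifluoromethanesulfonate, CC[Si](CC)(CC)OS(=O)(=O)C(F)(F)F
Why: Silylation of the tertiary alcohol at low temperature with excess base masks the oxygen, which could otherwise attack the anti-disposed epoxide in the basic steps that follow.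

Step 6
Reactants: 11 TES ether of the allyl carbinol
Product: 13 (4R)-4-[(1S,3R,6R)-6-methyl-7-oxabicyclo[4.1.0]heptan-3-yl]-4-[(triethylsilyl)oxy]pentan-1-ol, via B-alkyl-9-BBN adduct 12 (not isolated)
Conditions: 9-BBN (0.5 M in THF, 1.5 equiv), 0 °C → rt; then 3 M NaOH, 30 % H2O2, 0 °C → rt
Reagents that add atoms: hydrogen peroxide, OO
Why: Anti-Markovnikov hydroboration–oxidation of the terminal alkene; 9-BBN does not touch the trisubstituted epoxide or the silyl ether.

Step 7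
Reactants: 13 primary alcohol
Product: 14 (4R)-4-[(1S,3R,6R)-6-methyl-7-oxabicyclo[4.1.0]heptan-3-yl]-4-[(triethylsilyl)oxy]pentanal
Conditions: (n-Pr)4N[RuO4] (5 mol %), N-methylmorpholine N-oxide (1.5 equiv), 4 Å MS, CH2Cl2, rt
Reagents that add atoms: none
Why: Ley–Griffith oxidation converts the primary alcohol to the aldehyde under neutral conditions that spare the epoxide and silyl ether.

Step 8
Reactants: 14 aldehyde
Product: 16 triethyl{[(2R)-6-methyl-2-[(1S,3R,6R)-6-methyl-7-oxabicyclo[4.1.0]heptan-3-yl]hept-5-en-2-yl]oxy}silane, via oxaphosphetane 15 (not isolated)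
Conditions: i-PrPPh3I (2.0 equiv), n-BuLi (1.9 equiv), THF, 0 °C; then 14, −78 °C → rt
Reagents that add atoms: isopropyltriphenylphosphonium iodide, CC(C)[P+](c1ccccc1)(c1ccccc1)c1ccccc1.[I-]
Why: Wittig olefination with the non-stabilised isopropylidene ylide installs the Me2C=CH terminus; the ylide is symmetrical, so no alkene geometry arises.

Step 9
Reactants: 16 TES-protected alkene
Product: 17 (2R)-6-methyl-2-[(1S,3R,6R)-6-methyl-7-oxabicyclo[4.1.0]heptan-3-yl]hept-5-en-2-ol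
Conditions: Bu4NF (1 M in THF, 2 equiv), 0 °C → rt; used at once
Reagents that add atoms: none
Why: Fluoride-induced desilylation frees the tertiary alcohol without acid, which the hydroxy epoxide would not tolerate.

Step 10
Reactants: 17 tertiary alcohol
Product: 18 (1R,4R,6S)-4-[(2R,5S)-5-bromo-2,6,6-trimethyloxan-2-yl]-1-methyl-7-oxabicyclo[4.1.0]heptane
Conditions: NBS (1.1 equiv), solid NaHCO3, CH2Cl2, −20 → 0 °C, dark; chromatography on Et3N-washed silica
Reagents that add atoms: N-bromosuccinimide, O=C1CCC(=O)N1Br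
Why: Bromonium-induced 6-endo (Markovnikov) bromoetherification: the hydroxyl attacks the dimethyl-substituted carbon anti to bromine through a chair-like transition state with Br and the bulky cyclohexyl group equatorial, giving the (5S) bromide trans to the ring; the C5 epimer is expected in substantial amount and is removed by chromatography.

Step 11
Reactants: 18 bromo-oxane epoxide
Product: 19 (1S,2S,5R)-2-bromo-5-[(2R,5S)-5-bromo-2,6,6-trimethyloxan-2-yl]-2-methylcyclohexan-1-ol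
Conditions: 48 % aq. HBr (3 equiv), Et2O, −15 → 0 °C, 15 min
Reagents that add atoms: hydrogen bromide, Br
Why: Acid-mediated epoxide opening in which Markovnikov and Fürst–Plattner preferences coincide: bromide attacks the tertiary carbon with inversion, giving the axial tertiary bromide cis to the oxanyl group and the axial secondary alcohol.

Step 12
Reactants: 19 trans-diaxial bromohydrin
Product: 21 deoxy isocaespitol [(3S,6R)-3-bromo-6-[(1R,3S,4S)-4-bromo-3-chloro-4-methylcyclohexyl]-2,2,6-trimethyloxane], via alkoxyiminium chloride 20 (not isolated)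
Conditions: Me2C=C(Cl)NMe2 (1.5 equiv), CH2Cl2, 0 °C → rt (not heated)
Reagents that add atoms: 1-chloro-N,N,2-trimethylprop-1-en-1-amine (Ghosez reagent), CC(C)=C(Cl)N(C)C
Why: Neutral deoxychlorination with neighbouring-group participation: the antiperiplanar axial bromine displaces the activated oxygen and chloride reopens the bridged ion trans-diaxially at the secondary carbon (the sense shown by trans-limonene oxide, which also opens at C2), giving net retention and the diaxial bromide/chloride pair.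

**Compound list**
1 | (+)-limonene oxide, commercial cis/trans mixture (4R) | CC(=C)[C@@H]1CCC2(C)OC2C1 | starting material
2 | cis-(+)-limonene oxide, (1R,4R,6S)-1-methyl-4-(prop-1-en-2-yl)-7-oxabicyclo[4.1.0]heptane | CC(=C)[C@@H]1CC[C@@]2(C)O[C@H]2C1 | intermediate
3 | 3-methyl-3-[(1S,3R,6R)-6-methyl-7-oxabicyclo[4.1.0]heptan-3-yl]-1,2,4-trioxolane (epimers at the trioxolane carbon) | CC1(OCOO1)[C@@H]2CC[C@@]3(C)O[C@H]3C2 | intermediate (not isolated)
4 | 1-[(1S,3R,6R)-6-methyl-7-oxabicyclo[4.1.0]heptan-3-yl]ethan-1-one | CC(=O)[C@@H]1CC[C@@]2(C)O[C@H]2C1 | intermediate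
5 | allylmagnesium bromide | C=CC[Mg]Br | starting material
6 | triisopropyl borate | CC(C)OB(OC(C)C)OC(C)C | starting material
7 | bromomagnesium allyltriisopropoxyborate | C=CC[B-](OC(C)C)(OC(C)C)OC(C)C.[Mg+]Br | intermediate (not isolated)
8 | allyldiisopropoxyborane | C=CCB(OC(C)C)OC(C)C | intermediate
9 | diisopropyl (2R)-2-[(1S,3R,6R)-6-methyl-7-oxabicyclo[4.1.0]heptan-3-yl]pent-4-en-2-yl borate | C=CC[C@@](C)(OB(OC(C)C)OC(C)C)[C@@H]1CC[C@@]2(C)O[C@H]2C1 | intermediate (not isolated)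
10 | (2R)-2-[(1S,3R,6R)-6-methyl-7-oxabicyclo[4.1.0]heptan-3-yl]pent-4-en-2-ol | C=CC[C@@](C)(O)[C@@H]1CC[C@@]2(C)O[C@H]2C1 | intermediate
11 | triethyl{[(2R)-2-[(1S,3R,6R)-6-methyl-7-oxabicyclo[4.1.0]heptan-3-yl]pent-4-en-2-yl]oxy}silane | C=CC[C@@](C)(O[Si](CC)(CC)CC)[C@@H]1CC[C@@]2(C)O[C@H]2C1 | intermediate
12 | 9-{(4R)-4-[(1S,3R,6R)-6-methyl-7-oxabicyclo[4.1.0]heptan-3-yl]-4-[(triethylsilyl)oxy]pentyl}-9-borabicyclo[3.3.1]nonane | C1CCC2CCCC1B2CCC[C@@](C)(O[Si](CC)(CC)CC)[C@@H]3CC[C@@]4(C)O[C@H]4C3 | intermediate (not isolated)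
13 | (4R)-4-[(1S,3R,6R)-6-methyl-7-oxabicyclo[4.1.0]heptan-3-yl]-4-[(triethylsilyl)oxy]pentan-1-ol | OCCC[C@@](C)(O[Si](CC)(CC)CC)[C@@H]1CC[C@@]2(C)O[C@H]2C1 | intermediate
14 | (4R)-4-[(1S,3R,6R)-6-methyl-7-oxabicyclo[4.1.0]heptan-3-yl]-4-[(triethylsilyl)oxy]pentanal | O=CCC[C@@](C)(O[Si](CC)(CC)CC)[C@@H]1CC[C@@]2(C)O[C@H]2C1 | intermediate
15 | 3,3-dimethyl-2,2,2-triphenyl-4-{(3R)-3-[(1S,3R,6R)-6-methyl-7-oxabicyclo[4.1.0]heptan-3-yl]-3-[(triethylsilyl)oxy]butyl}-1,2λ5-oxaphosphetane (epimers at C4) | CC1(C)C(CC[C@@](C)(O[Si](CC)(CC)CC)[C@@H]2CC[C@@]3(C)O[C@H]3C2)OP1(c4ccccc4)(c5ccccc5)c6ccccc6 | intermediate (not isolated)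
16 | triethyl{[(2R)-6-methyl-2-[(1S,3R,6R)-6-methyl-7-oxabicyclo[4.1.0]heptan-3-yl]hept-5-en-2-yl]oxy}silane | CC(C)=CCC[C@@](C)(O[Si](CC)(CC)CC)[C@@H]1CC[C@@]2(C)O[C@H]2C1 | intermediate
17 | (2R)-6-methyl-2-[(1S,3R,6R)-6-methyl-7-oxabicyclo[4.1.0]heptan-3-yl]hept-5-en-2-ol | CC(C)=CCC[C@@](C)(O)[C@@H]1CC[C@@]2(C)O[C@H]2C1 | intermediate
18 | (1R,4R,6S)-4-[(2R,5S)-5-bromo-2,6,6-trimethyloxan-2-yl]-1-methyl-7-oxabicyclo[4.1.0]heptane | CC1(C)O[C@@](C)([C@@H]2CC[C@@]3(C)O[C@H]3C2)CC[C@@H]1Br | intermediate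
19 | (1S,2S,5R)-2-bromo-5-[(2R,5S)-5-bromo-2,6,6-trimethyloxan-2-yl]-2-methylcyclohexan-1-ol | CC1(C)O[C@@](C)([C@@H]2CC[C@](C)(Br)[C@@H](O)C2)CC[C@@H]1Br | intermediate
20 | N-[1-({(1S,2S,5R)-2-bromo-5-[(2R,5S)-5-bromo-2,6,6-trimethyloxan-2-yl]-2-methylcyclohexyl}oxy)-2-methylpropylidene]-N-methylmethanaminium chloride | CC1(C)O[C@@](C)([C@@H]2CC[C@](C)(Br)[C@@H](OC(C(C)C)=[N+](C)C)C2)CC[C@@H]1Br.[Cl-] | intermediate (not isolated)
21 | deoxy isocaespitol, (3S,6R)-3-bromo-6-[(1R,3S,4S)-4-bromo-3-chloro-4-methylcyclohexyl]-2,2,6-trimethyloxane | CC1(C)O[C@@](C)([C@@H]2CC[C@](C)(Br)[C@@H](Cl)C2)CC[C@@H]1Br | target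

**Totals and risks**

Total steps: 12. Longest linear sequence: 11 (steps 1, 2 and 4–12; step 3 is a one-step side branch).

Risk 1, step 4 (key allylboration). The α-branched aliphatic ketone may react slowly or give an insufficient diastereomer ratio at the new carbinol. The fallback sets out from 4 and comes back at 17. Horner–Wadsworth–Emmons olefination (triethyl phosphonoacetate, NaH, THF) gives ethyl (2E)-3-[(1S,3R,6R)-6-methyl-7-oxabicyclo[4.1.0]heptan-3-yl]but-2-enoate F1. Reduction with i-Bu2AlH gives (2E)-3-[(1S,3R,6R)-6-methyl-7-oxabicyclo[4.1.0]heptan-3-yl]but-2-en-1-ol F2. Sharpless asymmetric epoxidation (Ti(OiPr)4, L-(+)-diethyl tartrate, t-BuOOH, 4 Å MS, −20 °C) gives {(2S,3S)-3-methyl-3-[(1S,3R,6R)-6-methyl-7-oxabicyclo[4.1.0]heptan-3-yl]oxiran-2-yl}methanol F3. NaAlH2(OCH2CH2OMe)2 delivers hydride to C2 and gives (3R)-3-[(1S,3R,6R)-6-methyl-7-oxabicyclo[4.1.0]heptan-3-yl]butane-1,3-diol F4. TsCl/pyridine gives (3R)-3-hydroxy-3-[(1S,3R,6R)-6-methyl-7-oxabicyclo[4.1.0]heptan-3-yl]butyl 4-methylbenzenesulfonate F5. Me2C=CHMgBr with copper iodide (CuI, 10 mol %) in THF at −30 → 0 °C displaces the tosylate and gives 17.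

Risk 2, step 10 (bromoetherification). Selectivity at the C–Br centre may be modest, a 5-exo oxolane may form, and the hydroxy epoxide 17 is acid-labile. The fallback sets out from 16 and comes back at 21; it installs the ring halogens first and closes the oxane last, when the substrate tolerates more forcing bromonium conditions. LiBr/AcOH in THF opens the epoxide of 16 to (1S,2S,5R)-2-bromo-2-methyl-5-{(2R)-6-methyl-2-[(triethylsilyl)oxy]hept-5-en-2-yl}cyclohexan-1-ol F6. The Ghosez reagent in CH2Cl2 gives {[(2R)-2-[(1R,3S,4S)-4-bromo-3-chloro-4-methylcyclohexyl]-6-methylhept-5-en-2-yl]oxy}triethylsilane F7. HF·pyridine in THF gives (2R)-2-[(1R,3S,4S)-4-bromo-3-chloro-4-methylcyclohexyl]-6-methylhept-5-en-2-ol F8. NBS in (CF3)2CHOH at 0 °C then closes the oxane to 21.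

Risk 3, step 12 (chlorination with retention). Chloride may open the bridged bromonium ion at the tertiary carbon, giving the rearranged diequatorial 1-chloro-2-bromo isomer, or elimination may intervene. The fallback sets out from 18 and comes back at 21; it inverts the epoxide and brings in chloride first. Dilute HClO4 in THF/H2O at 0 °C gives (1S,2S,4R)-4-[(2R,5S)-5-bromo-2,6,6-trimethyloxan-2-yl]-1-methylcyclohexane-1,2-diol F9. MsCl/Et3N gives (1S,2S,5R)-5-[(2R,5S)-5-bromo-2,6,6-trimethyloxan-2-yl]-2-hydroxy-2-methylcyclohexyl methanesulfonate F10. K2CO3 in MeOH closes it to the inverted epoxide (1S,4R,6R)-4-[(2R,5S)-5-bromo-2,6,6-trimethyloxan-2-yl]-1-methyl-7-oxabicyclo[4.1.0]heptane F11. Li2CuCl4 in THF opens this trans-diaxially at the secondary carbon to (1S,2S,4R)-4-[(2R,5S)-5-bromo-2,6,6-trimethyloxan-2-yl]-2-chloro-1-methylcyclohexan-1-ol F12. 1-Bromo-N,N,2-trimethylprop-1-en-1-amine in CH2Cl2 replaces the tertiary hydroxyl by bromide with retention (chlorine-bridged ion pair, axial attack) and gives 21.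

**Further compounds**
F1 | step 4 | ethyl (2E)-3-[(1S,3R,6R)-6-methyl-7-oxabicyclo[4.1.0]heptan-3-yl]but-2-enoate | CCOC(=O)/C=C(\C)[C@@H]1CC[C@@]2(C)O[C@H]2C1
F2 | step 4 | (2E)-3-[(1S,3R,6R)-6-methyl-7-oxabicyclo[4.1.0]heptan-3-yl]but-2-en-1-ol | OC/C=C(\C)[C@@H]1CC[C@@]2(C)O[C@H]2C1
F3 | step 4 | {(2S,3S)-3-methyl-3-[(1S,3R,6R)-6-methyl-7-oxabicyclo[4.1.0]heptan-3-yl]oxiran-2-yl}methanol | OC[C@@H]1O[C@@]1(C)[C@@H]2CC[C@@]3(C)O[C@H]3C2
F4 | step 4 | (3R)-3-[(1S,3R,6R)-6-methyl-7-oxabicyclo[4.1.0]heptan-3-yl]butane-1,3-diol | OCC[C@@](C)(O)[C@@H]1CC[C@@]2(C)O[C@H]2C1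
F5 | step 4 | (3R)-3-hydroxy-3-[(1S,3R,6R)-6-methyl-7-oxabicyclo[4.1.0]heptan-3-yl]butyl 4-methylbenzenesulfonate | Cc1ccc(cc1)S(=O)(=O)OCC[C@@](C)(O)[C@@H]2CC[C@@]3(C)O[C@H]3C2
F6 | step 10 | (1S,2S,5R)-2-bromo-2-methyl-5-{(2R)-6-methyl-2-[(triethylsilyl)oxy]hept-5-en-2-yl}cyclohexan-1-ol | CC(C)=CCC[C@@](C)(O[Si](CC)(CC)CC)[C@@H]1CC[C@](C)(Br)[C@@H](O)C1
F7 | step 10 | {[(2R)-2-[(1R,3S,4S)-4-bromo-3-chloro-4-methylcyclohexyl]-6-methylhept-5-en-2-yl]oxy}triethylsilane | CC(C)=CCC[C@@](C)(O[Si](CC)(CC)CC)[C@@H]1CC[C@](C)(Br)[C@@H](Cl)C1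
F8 | step 10 | (2R)-2-[(1R,3S,4S)-4-bromo-3-chloro-4-methylcyclohexyl]-6-methylhept-5-en-2-ol | CC(C)=CCC[C@@](C)(O)[C@@H]1CC[C@](C)(Br)[C@@H](Cl)C1
F9 | step 12 | (1S,2S,4R)-4-[(2R,5S)-5-bromo-2,6,6-trimethyloxan-2-yl]-1-methylcyclohexane-1,2-diol | CC1(C)O[C@@](C)([C@@H]2CC[C@](C)(O)[C@@H](O)C2)CC[C@@H]1Br
F10 | step 12 | (1S,2S,5R)-5-[(2R,5S)-5-bromo-2,6,6-trimethyloxan-2-yl]-2-hydroxy-2-methylcyclohexyl methanesulfonate | CC1(C)O[C@@](C)([C@@H]2CC[C@](C)(O)[C@@H](OS(C)(=O)=O)C2)CC[C@@H]1Br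
F11 | step 12 | (1S,4R,6R)-4-[(2R,5S)-5-bromo-2,6,6-trimethyloxan-2-yl]-1-methyl-7-oxabicyclo[4.1.0]heptane | CC1(C)O[C@@](C)([C@@H]2CC[C@]3(C)O[C@@H]3C2)CC[C@@H]1Br
F12 | step 12 | (1S,2S,4R)-4-[(2R,5S)-5-bromo-2,6,6-trimethyloxan-2-yl]-2-chloro-1-methylcyclohexan-1-ol | CC1(C)O[C@@](C)([C@@H]2CC[C@](C)(O)[C@@H](Cl)C2)CC[C@@H]1Br
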